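## Retrosynthetic overview

1. Target 23 ⇒ bis-silyl ether 22 ⇒ C12–C13 bond by B-alkyl Suzuki coupling of the 9-BBN adduct of 9-vinyl diene 19 with bought 4-bromofuran-2(5H)-one 20; C9–C11 bond by Stille vinylation of enol triflate 18.
2. 5α-H/6α-OH ⇒ hydroboration of a Δ5 alkene, from dehydration of a 5β tertiary alcohol; 2α-OH ⇒ equilibrating reduction of a C2 ketone; C8=C9 ⇒ methylation and triflation of a C9 ketone.
3. C19 and the C4 quaternary centre ⇒ silicon-tethered radical hydroxymethylation of the C3=C4 enone, delivered from the 5β-OH.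
4. Key disconnection C9–C10 (closes ring B, formed second): enantioselective intramolecular Stetter reaction, in which the C9 aldehyde, as its carbene-derived acyl anion, adds to the enone β-carbon C10 of prochiral p-quinol 6 and creates the C10 quaternary centre.
5. Ring A comes first, as the aromatic ring of 2,6-dimethylphenol 1, dearomatised to quinone monoketal 2 and joined to the C6–C9 chain by Grignard addition.

Assumption: the (5aS,10bR) triazolium salt is taken to give the C10 configuration drawn for 7; if it gives the mirror image, its (5aR,10bS) enantiomer is used and nothing else changes.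

Convention: labdane numbering is used for all bicyclic compounds (ring A = C1–C5, C10; ring B = C5–C10; C17 on C8, C18 = 4α-methyl, C19 = 4β-CH2O, C20 on C10); β is the face of C20. The target is (2R,4S,5R,6S,10S).

## Route

Step 1
Reactants: 1 2,6-dimethylphenol
Product: 2 4,4-dimethoxy-2,6-dimethylcyclohexa-2,5-dien-1-one
Conditions: PhI(OAc)2 (2.1 equiv), MeOH, 0 → 23 °C
Reagents that add atoms: methanol, CO
Why: Oxidative dearomatisation of a para-unsubstituted phenol with trivalent iodine in methanol traps the para position twice with MeOH, giving the p-quinone monoketal whose only free carbonyl is the one flanked by the two methyls (future C5); no stereocentre.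

Step 2
Reactants: 2 4,4-dimethoxy-2,6-dimethylcyclohexa-2,5-dien-1-one; 3 4-chloro-1,1-diethoxybutane
Product: 6 4-hydroxy-3,5-dimethyl-4-(4-oxobutyl)cyclohexa-2,5-dien-1-one, via alkylmagnesium chloride 4 (not isolated), via ClMg alkoxide 5 (not isolated)
Conditions: 3, Mg, THF, 50 °C; then 2, LaCl3·2LiCl, THF, −20 → 0 °C; then 1 M HCl, THF, 0 → 23 °C
Reagents that add atoms: water, O
Why: Grignard 1,2-addition to the single carbonyl of 2 (the lanthanum salt suppresses enolisation and conjugate addition), then one acid treatment hydrolyses the quinone ketal and the diethyl acetal (p-quinol synthesis); 6 is achiral and sits partly as its spiro-lactol.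

Step 3
Reactants: 6 4-hydroxy-3,5-dimethyl-4-(4-oxobutyl)cyclohexa-2,5-dien-1-one
Product: 7 5β-hydroxy-4,10β-dimethyl-cis-octal-3-ene-2,9-dione
Conditions: (5aS,10bR)-2-(pentafluorophenyl)-5a,10b-dihydro-4H,6H-indeno[2,1-b][1,2,4]triazolo[4,3-d][1,4]oxazin-2-ium tetrafluoroborate (20 mol %), KN(SiMe3)2 (18 mol %), toluene, 23 °C
Reagents that add atoms: none
Why: Proposed new method: the open aldehyde form of 6 adds the triazolylidene to give a Breslow intermediate (acyl anion at C9) that attacks the β-carbon C10 of one of the two enantiotopic enone arms in a 6-exo Michael addition on the face of the tether, so the chiral carbene fixes the C10 quaternary centre and the tether forces cis fusion (5-OH syn to C20); the closest known chemistry is the carbene-catalysed desymmetrising intramolecular Stetter reaction of 4,4-disubstituted cyclohexadienones (known with oxygen-tethered aldehydes and five-membered ring closure) and Stetter formation of quaternary centres from β,β-disubstituted acceptors.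

Step 4
Reactants: 7 5β-hydroxy-4,10β-dimethyl-cis-octal-3-ene-2,9-dione
Product: 8 5β-O-[(bromomethyl)dimethylsilyl] ether of 7
Conditions: BrCH2SiMe2Cl, imidazole, CH2Cl2/DMF, 0 → 23 °C
Reagents that add atoms: (bromomethyl)chlorodimethylsilane, C[Si](C)(Cl)CBr
Why: Silyl ether formation with a small dimethylsilyl chloride reaches the hindered tertiary alcohol, installs the radical tether and masks the β-ketol against retro-aldol opening; no stereocentre changes.

Step 5
Reactants: 8 5β-O-[(bromomethyl)dimethylsilyl] ether of 7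
Product: 10 5β,19-dihydroxy-4α,10β-dimethyl-cis-decalin-2,9-dione, via cyclic siloxane 9 (not isolated)
Conditions: Bu3SnH (syringe pump), AIBN, PhH, 80 °C; then KF, KHCO3, 30 % H2O2, THF/MeOH, 23 °C
Reagents that add atoms: hydrogen peroxide, OO
Why: Stork–Nishiyama silicon-tethered 5-exo radical cyclisation: the nucleophilic α-silyl radical adds to the enone β-carbon C4 on the face of the tether (cis-fused five-membered siloxane), so C19 is β and C18 α, and Tamao oxidation turns C–Si into C–OH.

Step 6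
Reactants: 10 5β,19-dihydroxy-4α,10β-dimethyl-cis-decalin-2,9-dione
Product: 11 19-O-TBS ether of 10
Conditions: TBSCl, imidazole, DMF, 23 °C
Reagents that add atoms: tert-butyldimethylsilyl chloride, CC(C)(C)[Si](C)(C)Cl
Why: Selective silylation of the primary alcohol; the tertiary 5-OH does not react under these conditions.

Step 7
Reactants: 11 19-O-TBS ether of 10
Product: 12 19-(TBS-oxy)-4α,10β-dimethyl-Δ5-octalin-2,9-dione
Conditions: SOCl2, pyridine, CH2Cl2, −20 → 0 °C
Reagents that add atoms: none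
Why: E2 dehydration through the chlorosulfite; C4 and C10 are quaternary, so only C6 can lose a proton and only the Δ5 alkene can form, and pyridine avoids a free C5 cation (no methyl shift).

Step 8
Reactants: 12 19-(TBS-oxy)-4α,10β-dimethyl-Δ5-octalin-2,9-dione
Product: 13 2α-hydroxy-19-(TBS-oxy)-4α,10β-dimethyl-Δ5-octalin-9-one
Conditions: Al(OiPr)3 (0.5 equiv), iPrOH/toluene, acetone (2 vol %), 85 °C
Reagents that add atoms: none
Why: Meerwein–Ponndorf–Verley reduction under equilibrating conditions: the C9 carbonyl next to quaternary C10 reacts far more slowly, and reversible hydride transfer funnels C2 to the equatorial 2α-alcohol because the axial 2β epimer has syn-axial contacts with C20 and C19.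

Step 9
Reactants: 13 2α-hydroxy-19-(TBS-oxy)-4α,10β-dimethyl-Δ5-octalin-9-one
Product: 14 2α,19-bis(TBS-oxy)-4α,10β-dimethyl-Δ5-octalin-9-one
Conditions: TBSOTf, 2,6-lutidine, CH2Cl2, 0 °C
Reagents that add atoms: tert-butyldimethylsilyl triflate, CC(C)(C)[Si](C)(C)OS(=O)(=O)C(F)(F)F
Why: Silylation of the secondary alcohol so that the only acidic site left is C8.

Step 10
Reactants: 14 2α,19-bis(TBS-oxy)-4α,10β-dimethyl-Δ5-octalin-9-one
Product: 15 8-methyl derivative of 14 (C8 epimer mixture)
Conditions: LiN(iPr)2, THF, −78 °C; MeI, −78 → −20 °C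
Reagents that add atoms: iodomethane, CI
Why: Kinetic enolate alkylation; C8 is the only enolisable position because C10 is quaternary, and the new C8 stereocentre is removed in the next step.

Step 11
Reactants: 15 8-methyl derivative of 14
Product: 16 2α,19-bis(TBS-oxy)-Δ5,Δ8-dienyl 9-triflate
Conditions: KN(SiMe3)2, THF, −78 → 0 °C; PhNTf2, −78 → 23 °C
Reagents that add atoms: N-phenylbis(trifluoromethanesulfonimide), O=S(=O)(N(c1ccccc1)S(=O)(=O)C(F)(F)F)C(F)(F)F
Why: Deprotonation of the remaining C8–H gives the tetrasubstituted enolate and O-triflation (enol triflate formation) fixes the C8=C9 double bond.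

Step 12
Reactants: 16 2α,19-bis(TBS-oxy)-Δ5,Δ8-dienyl 9-triflate
Product: 18 6α-hydroxy-5α-H trans-fused 9-triflate, via alkylborane 17 (not isolated)
Conditions: BH3·THF, THF, 0 → 23 °C; then 3 M NaOAc (aq), 30 % H2O2, 0 → 23 °C
Reagents that add atoms: hydrogen peroxide, OO
Why: Hydroboration–oxidation: syn addition to Δ5 from the α face (the β face is blocked by axial C20 and C19) with boron on the less substituted C6 gives 5α-H (trans-decalin) and 6α-OH, while the electron-poor enol triflate alkene is untouched.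

Step 13
Reactants: 18 6α-hydroxy-5α-H trans-fused 9-triflate
Product: 19 9-vinyl diene (2α,19-bis(TBS-oxy)-6α-ol)
Conditions: Bu3SnCH=CH2, Pd(PPh3)4 (5 mol %), LiCl, THF, 65 °C
Reagents that add atoms: tributyl(vinyl)stannane, C=C[Sn](CCCC)(CCCC)CCCC
Why: Stille coupling on zerovalent palladium; hindered 2,6,6-trisubstituted cyclohexenyl triflates of this kind couple reliably with LiCl, and the free 6-OH is tolerated.

Step 14
Reactants: 19 9-vinyl diene; 20 4-bromofuran-2(5H)-one
Product: 22 2,19-bis-O-TBS ether of the target, via B-alkyl-9-BBN adduct 21 (not isolated)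
Conditions: 9-BBN dimer (excess), THF, 0 → 23 °C; then 20, PdCl2(dppf) (5 mol %), AsPh3, K3PO4 (aq), DMF, 23 °C
Reagents that add atoms: none
Why: 9-BBN hydroborates only the terminal vinyl group (anti-Markovnikov; the tetrasubstituted alkene is inert) and B-alkyl Suzuki–Miyaura coupling with the β-bromobutenolide forms C12–C13.

Step 15
Reactants: 22 2,19-bis-O-TBS ether of the target
Product: 23 2α,6α,19-trihydroxylabda-8,13-dien-15,16-olide (target)
Conditions: HF·pyridine, pyridine/THF, 0 → 23 °C
Reagents that add atoms: none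
Why: Fluoride desilylation of both silyl ethers under buffered conditions that leave the butenolide and the tetrasubstituted alkene alone; no stereocentre is touched.

## Compound list

1 | 2,6-dimethylphenol | Cc1cccc(C)c1O | starting material
2 | 4,4-dimethoxy-2,6-dimethylcyclohexa-2,5-dien-1-one | COC1(OC)C=C(C)C(=O)C(C)=C1 | intermediate
3 | 4-chloro-1,1-diethoxybutane | CCOC(CCCCl)OCC | starting material
4 | (4,4-diethoxybutyl)magnesium chloride | CCOC(CCC[Mg]Cl)OCC | intermediate
5 | ClMg alkoxide of 1-(4,4-diethoxybutyl)-4,4-dimethoxy-2,6-dimethylcyclohexa-2,5-dien-1-ol | CCOC(CCCC1(O[Mg]Cl)C(C)=CC(OC)(OC)C=C1C)OCC | intermediate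
6 | 4-hydroxy-3,5-dimethyl-4-(4-oxobutyl)cyclohexa-2,5-dien-1-one | O=CCCCC1(O)C(C)=CC(=O)C=C1C | intermediate
7 | 5β-hydroxy-4,10β-dimethyl-cis-octal-3-ene-2,9-dione | O=C1[C@@]2(C)CC(=O)C=C(C)[C@@]2(O)CCC1 | intermediate
8 | 5β-O-[(bromomethyl)dimethylsilyl] ether of 7 | O=C1[C@@]2(C)CC(=O)C=C(C)[C@@]2(O[Si](C)(C)CBr)CCC1 | intermediate
9 | cyclic siloxane (C19–SiMe2–O–C5; 4α-methyl; 2,9-dione) | O=C1[C@@]2(C)CC(=O)C[C@](C)(C[Si](C)(C)O3)[C@@]23CCC1 | intermediate
10 | 5β,19-dihydroxy-4α,10β-dimethyl-cis-decalin-2,9-dione | O=C1[C@@]2(C)CC(=O)C[C@](C)(CO)[C@@]2(O)CCC1 | intermediate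
11 | 19-O-TBS ether of 10 | O=C1[C@@]2(C)CC(=O)C[C@](C)(CO[Si](C)(C)C(C)(C)C)[C@@]2(O)CCC1 | intermediate
12 | 19-(TBS-oxy)-4α,10β-dimethyl-Δ5-octalin-2,9-dione | O=C1[C@@]2(C)CC(=O)C[C@](C)(CO[Si](C)(C)C(C)(C)C)C2=CCC1 | intermediate
13 | 2α-hydroxy-19-(TBS-oxy)-4α,10β-dimethyl-Δ5-octalin-9-one | O=C1[C@@]2(C)C[C@@H](O)C[C@](C)(CO[Si](C)(C)C(C)(C)C)C2=CCC1 | intermediate
14 | 2α,19-bis(TBS-oxy)-4α,10β-dimethyl-Δ5-octalin-9-one | O=C1[C@@]2(C)C[C@@H](O[Si](C)(C)C(C)(C)C)C[C@](C)(CO[Si](C)(C)C(C)(C)C)C2=CCC1 | intermediate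
15 | 8-methyl derivative of 14 (C8 epimers) | O=C1[C@@]2(C)C[C@@H](O[Si](C)(C)C(C)(C)C)C[C@](C)(CO[Si](C)(C)C(C)(C)C)C2=CCC1C | intermediate
16 | 2α,19-bis(TBS-oxy)-Δ5,Δ8-dienyl 9-triflate | CC1=C(OS(=O)(=O)C(F)(F)F)[C@@]2(C)C[C@@H](O[Si](C)(C)C(C)(C)C)C[C@](C)(CO[Si](C)(C)C(C)(C)C)C2=CC1 | intermediate
17 | 6α-boryl-5α-H alkylborane from 16 | CC1=C(OS(=O)(=O)C(F)(F)F)[C@@]2(C)C[C@@H](O[Si](C)(C)C(C)(C)C)C[C@](C)(CO[Si](C)(C)C(C)(C)C)[C@@H]2[C@@H](B)C1 | intermediate
18 | 6α-hydroxy-5α-H trans-fused 9-triflate | CC1=C(OS(=O)(=O)C(F)(F)F)[C@@]2(C)C[C@@H](O[Si](C)(C)C(C)(C)C)C[C@](C)(CO[Si](C)(C)C(C)(C)C)[C@@H]2[C@@H](O)C1 | intermediate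
19 | 9-vinyl diene (2α,19-bis(TBS-oxy)-6α-ol) | CC1=C(C=C)[C@@]2(C)C[C@@H](O[Si](C)(C)C(C)(C)C)C[C@](C)(CO[Si](C)(C)C(C)(C)C)[C@@H]2[C@@H](O)C1 | intermediate
20 | 4-bromofuran-2(5H)-one | O=C1C=C(Br)CO1 | starting material
21 | B-alkyl-9-BBN adduct of 19 (C12–B; 6-O–B borinate) | CC1=C(CCB3C4CCCC3CCC4)[C@@]2(C)C[C@@H](O[Si](C)(C)C(C)(C)C)C[C@](C)(CO[Si](C)(C)C(C)(C)C)[C@@H]2[C@@H](OB3C4CCCC3CCC4)C1 | intermediate
22 | 2,19-bis-O-TBS ether of the target | CC1=C(CCC2=CC(=O)OC2)[C@@]2(C)C[C@@H](O[Si](C)(C)C(C)(C)C)C[C@](C)(CO[Si](C)(C)C(C)(C)C)[C@@H]2[C@@H](O)C1 | intermediate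
23 | 2α,6α,19-trihydroxylabda-8,13-dien-15,16-olide, (2R,4S,5R,6S,10S) | CC1=C(CCC2=CC(=O)OC2)[C@@]2(C)C[C@@H](O)C[C@](C)(CO)[C@@H]2[C@@H](O)C1 | target

## Step count and risks

Total steps: 15. Longest linear sequence: 15 (the route is fully linear; 3 and 20 are bought).

Most likely to fail:

**Step 3 (Stetter cyclisation).** The aldehyde is largely tied up as a lactol, the ring closure is six-membered onto a β-methyl enone, and the product is a β-ketol that base could racemise by retro-aldol opening (hence base kept below the catalyst loading and prompt silylation in step 4). Fallback, setting out from 2 and coming back at 7: the same C9–C10 bond is made with a nitronate as the acyl-anion equivalent. Addition of 4-chlorobutylmagnesium bromide to 2 and mild acid hydrolysis give 4-(4-chlorobutyl)-4-hydroxy-3,5-dimethylcyclohexa-2,5-dien-1-one F1. NaNO2 with catalytic NaI in DMF gives 4-hydroxy-3,5-dimethyl-4-(4-nitrobutyl)cyclohexa-2,5-dien-1-one F2. A bifunctional cinchona-derived amine–thiourea catalyst effects the desymmetrising intramolecular nitro-Michael addition to the cis-fused 9-nitro enone F3. A buffered TiCl3 Nef reaction converts C9–NO2 into the C9 ketone, which is 7.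

**Step 8 (equilibrating reduction).** It needs C2 to react and epimerise faster than C9 is reduced. Fallback, setting out from 12 and coming back at 13: NaBH4 in MeOH at −40 °C reduces only C2 from the open α face to the axial 2β-alcohol F4. Mitsunobu inversion (4-nitrobenzoic acid, PPh3, DIAD) gives the 2α-(4-nitrobenzoate) F5. K2CO3 in MeOH then gives 13.

**Step 12 (hydroboration).** The Δ5 alkene lies between two quaternary carbons and may be too slow or not face-selective enough. Fallback, setting out from 16 and coming back at 18: mCPBA epoxidises Δ5 from the α face to the 5α,6α-epoxide F6. Trivalent titanium (Cp2TiCl from Cp2TiCl2 and Mn, with 1,4-cyclohexadiene and collidine hydrochloride) opens it homolytically to the tertiary C5 radical, which takes hydrogen on the α face. This gives the anti-Markovnikov 6α-alcohol with 5α-H, which is 18.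

Further compounds
F1 | step 3 | 4-(4-chlorobutyl)-4-hydroxy-3,5-dimethylcyclohexa-2,5-dien-1-one | ClCCCCC1(O)C(C)=CC(=O)C=C1C
F2 | step 3 | 4-hydroxy-3,5-dimethyl-4-(4-nitrobutyl)cyclohexa-2,5-dien-1-one | O=[N+]([O-])CCCCC1(O)C(C)=CC(=O)C=C1C
F3 | step 3 | 5β-hydroxy-4,10β-dimethyl-9-nitro-cis-octal-3-en-2-one | [O-][N+](=O)C1[C@@]2(C)CC(=O)C=C(C)[C@@]2(O)CCC1
F4 | step 8 | 2β-hydroxy-19-(TBS-oxy)-4α,10β-dimethyl-Δ5-octalin-9-one | O=C1[C@@]2(C)C[C@H](O)C[C@](C)(CO[Si](C)(C)C(C)(C)C)C2=CCC1
F5 | step 8 | 2α-(4-nitrobenzoyloxy)-19-(TBS-oxy)-4α,10β-dimethyl-Δ5-octalin-9-one | O=C1[C@@]2(C)C[C@@H](OC(=O)c3ccc(cc3)[N+](=O)[O-])C[C@](C)(CO[Si](C)(C)C(C)(C)C)C2=CCC1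
F6 | step 12 | 5α,6α-epoxide of 16 | CC1=C(OS(=O)(=O)C(F)(F)F)[C@@]2(C)C[C@@H](O[Si](C)(C)C(C)(C)C)C[C@](C)(CO[Si](C)(C)C(C)(C)C)[C@]2(O3)[C@@H]3C1
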